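Locants: oxolane O1, C2 (ring B), C3, C4, C5 (ring A, free guaiacyl). Arm C7''(OH)–C8''(O–ring B)–C9'' carries ring C.

**Plan**
1. Cuts, in order: the two ArO–Ts bonds and the one O–Ac bond (protecting groups); C1(ring B)–C2; in the oxolane half C2–C3 (CO) and C4–C5 (crotyl); in the arm C8''–O4(ring B) and C7''–C1(ring C).
2. Enabling feature: C2 is α to O1 and, once arylated, benzylic to ring B at the position para to the ether oxygen O4. The O1=C2 oxocarbenium ion therefore accepts ring B at its boron-bearing C1. The O1–C2 bond of the adduct stays reversibly ionisable, so C2 settles trans to Me-3.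
3. Helpers: tosylates make rings A and C electron-poor and shut the two other benzylic C–O bonds (C5–O1, C7''–O) during that event. BF3K marks the reacting carbon of ring B. All helpers leave in the event or in the last step.
4. Forward: vanillin tosylate → syn-crotylation → branched hydroformylation (oxolane closes as a lactol) → acetate. Lactate → aryl ether → ketone → threo alcohol → trifluoroborate. Then union and global deprotection.
5. Stereochemistry: C5 and C4 come from one catalytic asymmetric crotylboration, C3 is relayed from C4, and C2 from C3. C8'' is bought as (S)-lactate and inverted, and C7'' is relayed from C8'' (Felkin–Anh).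

Key step: step 12

Remark: lactol 7 and acetate 8 are taken as anomeric mixtures and aldehyde 6 as a mixture at its α-carbon, so these centres carry no configuration in the SMILES.

**Step 1**
Reactants: 1 vanillin
Product: 2 O-tosylvanillin (4-formyl-2-methoxyphenyl 4-methylbenzenesulfonate)
Conditions: TsCl, Et3N, DMAP (cat.), CH2Cl2, 0 °C → rt
Reagents that add atoms: p-toluenesulfonyl chloride, Cc1ccc(S(=O)(=O)Cl)cc1
Why: Sulfonylation of a phenol (Schotten–Baumann-type O-tosylation); the tosylate protects the phenol and makes ring A electron-poor, which later keeps the C5–O1 bond from ionising.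

**Step 2**
Reactants: 2 O-tosylvanillin; 3 (Z)-crotylboronic acid pinacol ester
Product: 5 4-[(1S,2R)-1-hydroxy-2-methylbut-3-en-1-yl]-2-methoxyphenyl tosylate (syn homoallylic alcohol), via borate ester 4 (not isolated)
Conditions: (S)-TRIP (5 mol %), 4 Å MS, toluene, −30 °C; aq. work-up
Reagents that add atoms: none
Why: Chiral-phosphoric-acid-catalysed asymmetric crotylboration through a closed chair transition state: the (Z)-boronate gives the syn (later 4,5-cis) pair and the (S)-catalyst, the antipode of the one that converts benzaldehyde into the (R)-homoallylic alcohol, should expose the Si face, so that C5 (S) and C4 (R) are set in one event.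

**Step 3**
Reactants: 5 syn homoallylic alcohol
Product: 7 (3R,4R,5S)-5-(3-methoxy-4-tosyloxyphenyl)-3,4-dimethyloxolan-2-ol (lactol; 3,4-trans-4,5-cis; anomers), via hydroxy aldehyde 6 (not isolated)
Conditions: Rh(acac)(CO)2 (1 mol %), Ph2POMe (10 mol %), CO/H2 (1:1, 30 bar), 4 Å MS, THF, 40 °C; then DBU (20 mol %), CH2Cl2, rt
Reagents that add atoms: carbon monoxide, [C-]#[O+]
Why: Branch-selective hydroformylation of a homoallylic alcohol under a reversibly bound phosphinite directing group (the six-membered Rh chelate favours the internal Rh–alkyl), followed by spontaneous lactol closure; C3 is relayed from C4, first in the chair-like chelate and then thermodynamically, because DBU equilibrates the α-carbon of the open aldehyde 6 towards Me-3 trans to Me-4.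

**Step 4**
Reactants: 7 lactol
Product: 8 (3R,4R,5S)-5-(3-methoxy-4-tosyloxyphenyl)-3,4-dimethyloxolan-2-yl acetate (anomers)
Conditions: Ac2O, pyridine, DMAP (cat.), CH2Cl2, 0 °C
Reagents that add atoms: acetic anhydride, CC(=O)OC(C)=O
Why: O-Acylation of the lactol gives an anomeric acetate that a Lewis acid ionises at low temperature; the anomeric configuration is lost in step 12 and needs no control.

**Step 5**
Reactants: 9 ethyl (S)-lactate; 10 4-bromo-2-methoxyphenol
Product: 11 ethyl (R)-2-(4-bromo-2-methoxyphenoxy)propanoate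
Conditions: PPh3, DIAD, THF, 0 °C → rt
Reagents that add atoms: none
Why: Mitsunobu etherification, an SN2 displacement with inversion, turns the bought (S)-carbinol centre into the (R)-aryloxy centre C8''.

**Step 6**
Reactants: 11 ethyl (R)-2-(4-bromo-2-methoxyphenoxy)propanoate
Product: 12 (R)-2-(4-bromo-2-methoxyphenoxy)-N-methoxy-N-methylpropanamide
Conditions: MeNHOMe·HCl, i-PrMgCl, THF, −20 °C
Reagents that add atoms: N,O-dimethylhydroxylamine hydrochloride, CNOC.Cl
Why: Weinreb amide formation by aminolysis of the ester with the chloromagnesium amide, fast enough at −20 °C to leave the α-stereocentre untouched.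

**Step 7**
Reactants: 13 4-iodo-2-methoxyphenol
Product: 14 4-iodo-2-methoxyphenyl tosylate
Conditions: TsCl, Et3N, DMAP (cat.), CH2Cl2, 0 °C → rt
Reagents that add atoms: p-toluenesulfonyl chloride, Cc1ccc(S(=O)(=O)Cl)cc1
Why: O-Tosylation of a phenol, which installs on ring C the same protecting and deactivating group as on ring A.

**Step 8**
Reactants: 14 4-iodo-2-methoxyphenyl tosylate; 12 Weinreb amide
Product: 16 (R)-2-(4-bromo-2-methoxyphenoxy)-1-(3-methoxy-4-tosyloxyphenyl)propan-1-one, via arylmagnesium chloride 15 (not isolated)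
Conditions: 14, i-PrMgCl·LiCl, THF, −20 °C; then 12, −20 → 0 °C; cold aq. NH4Cl
Reagents that add atoms: isopropylmagnesium chloride–lithium chloride, CC(C)[Mg]Cl.[Li+].[Cl-] (supplies the MgCl of 15; nothing of it stays in 16)
Why: Iodine–magnesium exchange with the turbo-Grignard reagent is much faster than attack on the sulfonate or exchange of the electron-rich aryl bromide of 12, and the Weinreb ketone synthesis stops at the chelated tetrahedral intermediate, which also protects C8'' from enolisation until the cold quench.

**Step 9**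
Reactants: 16 ketone
Product: 17 (1R,2R)-2-(4-bromo-2-methoxyphenoxy)-1-(3-methoxy-4-tosyloxyphenyl)propan-1-ol (threo)
Conditions: L-Selectride, THF, −78 °C; then H2O2, pH 7 buffer, 0 °C
Reagents that add atoms: none
Why: Substrate-controlled reduction under the polar Felkin–Anh model: with the C8''–OAr bond perpendicular to the carbonyl plane the bulky hydride enters anti to it and past H-8'', which should give the syn (threo) 7''R,8''R alcohol.

**Step 10**
Reactants: 17 threo alcohol
Product: 18 (1R,2R)-2-(4-bromo-2-methoxyphenoxy)-1-(3-methoxy-4-tosyloxyphenyl)propyl acetate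
Conditions: Ac2O, pyridine, DMAP (cat.), CH2Cl2, rt
Reagents that add atoms: acetic anhydride, CC(=O)OC(C)=O
Why: Acetylation masks the only free OH, which would otherwise bind BF3 and compete as an O-nucleophile in step 12, and the ester falls off in the last step.

**Step 11**
Reactants: 18 threo acetate
Product: 20 potassium {4-[(1R,2R)-1-acetoxy-1-(3-methoxy-4-tosyloxyphenyl)propan-2-yl]oxy-3-methoxyphenyl}trifluoroborate, via pinacol boronate 19 (not isolated)
Conditions: B2pin2, PdCl2(dppf) (3 mol %), KOAc, 1,4-dioxane, 85 °C; filter, then KHF2, MeOH–H2O, rt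
Reagents that add atoms: bis(pinacolato)diboron, CC1(C)OB(OC1(C)C)B1OC(C)(C)C(C)(C)O1; potassium hydrogen difluoride, F.[F-].[K+]
Why: Miyaura borylation of the aryl bromide (aryl tosylates and the secondary benzylic acetate are not expected to add oxidatively to Pd/dppf under these conditions) followed by pinacol–fluoride exchange with KHF2 gives the bench-stable ipso-nucleophile.

**Step 12**
Reactants: 8 oxolanyl acetate; 20 potassium aryltrifluoroborate
Product: 23 O-acetyl-bis-O-tosyl derivative of the target (2R,3R,4R,5S,7''R,8''R), via oxocarbenium ion 21 (not isolated), via C2 epimer 22 (not isolated)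
Conditions: BF3·OEt2 (3 equiv), 8 (1.2 equiv), CH2Cl2–MeCN, −40 → 0 °C, held at 0 °C until the C2 epimers no longer change; aq. NaHCO3
Reagents that add atoms: none
Why: BF3·OEt2 ionises the anomeric acetate of 8 to the O1=C2 oxocarbenium ion 21, and the boron-bearing C1 of ring B in 20, activated by the para ether oxygen and by the C–B bond, attacks it in an ipso-SEAr step whose Wheland intermediate loses boron to leave the aryl–C2 bond. The closest known reaction types are the BF3-promoted coupling of potassium organotrifluoroborates with acetals and furanosyl donors, the Friedel–Crafts arylation of 2-alkoxyoxolanes, and the BF3-promoted epimerisation of 2,5-diaryl-3,4-dimethyloxolanes. No ring is formed in the net reaction; the only closure is the re-closure of the ring-opened p-alkoxybenzyl cation by O1, a 5-exo-trig process. C2 is the only new stereocentre and is controlled by Me-3: attack on the inside face of the envelope may first give some 2,3-cis epimer 22, but the O1–C2 bond of either adduct is a p-alkoxybenzylic ether that BF3 opens and re-closes at 0 °C, so the mixture should drain to the more stable 2,3-trans (2R) isomer 23. The step needs site selectivity among three arene rings, secured by the C–B bond (an unmarked ring B would be expected to react para to OMe instead), and selectivity among three benzylic C–O bonds, secured by the tosylates, which make cations at C5 and C7'' far less accessible than at C2 so that the less stable 4,5-cis relationship and the threo arm persist. Keeping 20 as the limiting component leaves no aryl nucleophile that could trap the open cation during the equilibration.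

**Step 13**
Reactants: 23 protected target
Product: 24 target CNP0171079.2
Conditions: Mg turnings (excess), MeOH–THF, rt, sonication; aq. NH4Cl
Reagents that add atoms: none
Why: Reductive S–O cleavage of aryl tosylates by single-electron transfer from Mg in MeOH, with transesterification of the acetate by the Mg(OMe)2 formed, runs at room temperature without acid, so that the p-hydroxybenzylic C–O bonds and all six stereocentres should stay intact.

**Compound list**
1 | vanillin | COc1cc(C=O)ccc1O | starting material
2 | O-tosylvanillin | COc1cc(C=O)ccc1OS(=O)(=O)c1ccc(C)cc1 | intermediate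
3 | (Z)-crotylboronic acid pinacol ester | C/C=C\CB1OC(C)(C)C(C)(C)O1 | starting material
4 | O-Bpin borate ester of 5 | CC1(C)OB(O[C@H](c2ccc(OS(=O)(=O)c3ccc(C)cc3)c(OC)c2)[C@H](C)C=C)OC1(C)C | intermediate
5 | 4-[(1S,2R)-1-hydroxy-2-methylbut-3-en-1-yl]-2-methoxyphenyl tosylate | O[C@H](c1ccc(OS(=O)(=O)c2ccc(C)cc2)c(OC)c1)[C@H](C)C=C | intermediate
6 | (3R,4S)-4-hydroxy-4-(3-methoxy-4-tosyloxyphenyl)-2,3-dimethylbutanal (C2 epimers) | O[C@H](c1ccc(OS(=O)(=O)c2ccc(C)cc2)c(OC)c1)[C@H](C)C(C)C=O | intermediate
7 | (3R,4R,5S)-5-(3-methoxy-4-tosyloxyphenyl)-3,4-dimethyloxolan-2-ol | OC1O[C@H](c2ccc(OS(=O)(=O)c3ccc(C)cc3)c(OC)c2)[C@H](C)[C@H]1C | intermediate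
8 | (3R,4R,5S)-5-(3-methoxy-4-tosyloxyphenyl)-3,4-dimethyloxolan-2-yl acetate | CC(=O)OC1O[C@H](c2ccc(OS(=O)(=O)c3ccc(C)cc3)c(OC)c2)[C@H](C)[C@H]1C | intermediate
9 | ethyl (S)-lactate | C[C@H](O)C(=O)OCC | starting material
10 | 4-bromo-2-methoxyphenol | COc1cc(Br)ccc1O | starting material
11 | ethyl (R)-2-(4-bromo-2-methoxyphenoxy)propanoate | CCOC(=O)[C@@H](C)Oc1ccc(Br)cc1OC | intermediate
12 | (R)-2-(4-bromo-2-methoxyphenoxy)-N-methoxy-N-methylpropanamide | CON(C)C(=O)[C@@H](C)Oc1ccc(Br)cc1OC | intermediate
13 | 4-iodo-2-methoxyphenol | COc1cc(I)ccc1O | starting material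
14 | 4-iodo-2-methoxyphenyl tosylate | COc1cc(I)ccc1OS(=O)(=O)c1ccc(C)cc1 | intermediate
15 | (3-methoxy-4-tosyloxyphenyl)magnesium chloride | COc1cc([Mg]Cl)ccc1OS(=O)(=O)c1ccc(C)cc1 | intermediate
16 | (R)-2-(4-bromo-2-methoxyphenoxy)-1-(3-methoxy-4-tosyloxyphenyl)propan-1-one | COc1cc(C(=O)[C@@H](C)Oc2ccc(Br)cc2OC)ccc1OS(=O)(=O)c1ccc(C)cc1 | intermediate
17 | (1R,2R)-2-(4-bromo-2-methoxyphenoxy)-1-(3-methoxy-4-tosyloxyphenyl)propan-1-ol | COc1cc([C@@H](O)[C@@H](C)Oc2ccc(Br)cc2OC)ccc1OS(=O)(=O)c1ccc(C)cc1 | intermediate
18 | (1R,2R)-2-(4-bromo-2-methoxyphenoxy)-1-(3-methoxy-4-tosyloxyphenyl)propyl acetate | COc1cc([C@@H](OC(C)=O)[C@@H](C)Oc2ccc(Br)cc2OC)ccc1OS(=O)(=O)c1ccc(C)cc1 | intermediate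
19 | pinacol boronate of 18 (Bpin in place of Br) | COc1cc([C@@H](OC(C)=O)[C@@H](C)Oc2ccc(B3OC(C)(C)C(C)(C)O3)cc2OC)ccc1OS(=O)(=O)c1ccc(C)cc1 | intermediate
20 | potassium aryltrifluoroborate (BF3K in place of Br in 18) | [K+].COc1cc([C@@H](OC(C)=O)[C@@H](C)Oc2ccc([B-](F)(F)F)cc2OC)ccc1OS(=O)(=O)c1ccc(C)cc1 | intermediate
21 | (3R,4R,5S)-oxolan-1-ium-1(2)-ene (O1=C2 oxocarbenium ion from 8) | C1=[O+][C@H](c2ccc(OS(=O)(=O)c3ccc(C)cc3)c(OC)c2)[C@H](C)[C@H]1C | intermediate
22 | (2S)-epimer of 23 (2,3-cis-3,4-trans-4,5-cis) | COc1cc([C@@H](OC(C)=O)[C@@H](C)Oc2ccc([C@H]3O[C@H](c4ccc(OS(=O)(=O)c5ccc(C)cc5)c(OC)c4)[C@H](C)[C@H]3C)cc2OC)ccc1OS(=O)(=O)c1ccc(C)cc1 | intermediate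
23 | O-acetyl-bis-O-tosyl target (2,3-trans-3,4-trans-4,5-cis) | COc1cc([C@@H](OC(C)=O)[C@@H](C)Oc2ccc([C@@H]3O[C@H](c4ccc(OS(=O)(=O)c5ccc(C)cc5)c(OC)c4)[C@H](C)[C@H]3C)cc2OC)ccc1OS(=O)(=O)c1ccc(C)cc1 | intermediate
24 | CNP0171079.2 | COc1cc([C@@H](O)[C@@H](C)Oc2ccc([C@@H]3O[C@H](c4ccc(O)c(OC)c4)[C@H](C)[C@H]3C)cc2OC)ccc1O | target

Total step count: 13.
Longest linear sequence: 8 (steps 5, 6, 8, 9, 10, 11, 12, 13).

**Steps most likely to fail**

**Step 12.**
- What may go wrong:
  - Ring B may lose boron by protodeboronation before ipso attack, followed by unselective C–H alkylation.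
  - The equilibration at C2 may stay incomplete.
  - The ring-opened cation may be captured by ring A instead of by O1.
- The fallback separates C–C bond formation from the stereodefining ring closure. It sets out from lactol 7 and trifluoroborate 20.
  - A Rh(I)-catalysed 1,2-addition of the arylboron reagent to the hydroxy-aldehyde tautomer of 7 (Rh(acac)(CO)2, dppf, DME–H2O, 80 °C) forms the same aryl–C2 bond under neutral conditions. It gives the 1,4-diol F1 as a mixture at the new carbinol carbon.
  - Catalytic camphorsulfonic acid in CH2Cl2 at 0 °C then ionises only the ring-B carbinol.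
  - The C5 hydroxyl, whose own C–O bond is held by the tosylate of ring A, closes the oxolane (5-exo-trig) with retention at C5 and with the aryl group trans to Me-3.
  - The route is rejoined at 23.

**Step 3.**
- What may go wrong: linear hydroformylation or alkene isomerisation may compete with the directed branched pathway, and the equilibration at C3 may be slow.
- The fallback builds C2 and the C3 methyl group in separate, classical operations. It sets out from 5.
  - Hydroboration with 9-BBN and oxidative work-up gives the diol F2.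
  - TEMPO/PhI(OAc)2 oxidises the primary alcohol and closes the cis-lactone F3.
  - LiHMDS then MeI at −78 °C methylates the enolate on the face opposite to Me-4 and ring A to give the trans,cis-lactone F4.
  - DIBAL-H at −78 °C returns to lactol 7.

**Step 9.**
- What may go wrong: facial selectivity may be poor, because the aryloxy group is only a moderate polar director.
- The fallback replaces substrate control by catalyst control. It sets out from 16.
  - A Noyori asymmetric transfer hydrogenation is run with RuCl[(S,S)-TsDPEN](p-cymene) in HCO2H–Et3N.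
  - This is the catalyst series that gives (S)-1-phenylethanol, which corresponds to 7''R here because C8'' outranks the aryl group.
  - It delivers 17 directly; no new compound arises (F0).

**Further compounds**
F1 | step 12 | (1R,2R)-2-{4-[(2R,3R,4S)-1,4-dihydroxy-4-(3-methoxy-4-tosyloxyphenyl)-2,3-dimethylbutyl]-2-methoxyphenoxy}-1-(3-methoxy-4-tosyloxyphenyl)propyl acetate (C1 carbinol epimers) | COc1cc([C@@H](OC(C)=O)[C@@H](C)Oc2ccc(C(O)[C@H](C)[C@@H](C)[C@H](O)c3ccc(OS(=O)(=O)c4ccc(C)cc4)c(OC)c3)cc2OC)ccc1OS(=O)(=O)c1ccc(C)cc1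
F2 | step 3 | (1S,2R)-1-(3-methoxy-4-tosyloxyphenyl)-2-methylbutane-1,4-diol | O[C@H](c1ccc(OS(=O)(=O)c2ccc(C)cc2)c(OC)c1)[C@H](C)CCO
F3 | step 3 | (4R,5S)-5-(3-methoxy-4-tosyloxyphenyl)-4-methyloxolan-2-one | O=C1O[C@H](c2ccc(OS(=O)(=O)c3ccc(C)cc3)c(OC)c2)[C@H](C)C1
F4 | step 3 | (3R,4R,5S)-5-(3-methoxy-4-tosyloxyphenyl)-3,4-dimethyloxolan-2-one | O=C1O[C@H](c2ccc(OS(=O)(=O)c3ccc(C)cc3)c(OC)c2)[C@H](C)[C@H]1C
F0 | step 9 | none | none
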